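**Retrosynthetic overview**
1. Target 22 ⇒ terminal alkyne 20 + 3-methylbut-2-enoic acid (ruthenium-catalysed anti-Markovnikov addition gives the Z enol ester last).
2. 20 ⇒ exocyclic methylene ketone 18 + acetyl radical from pyruvic acid: the acetyl C–CH2 bond of the 1,4-diketone is the key bond, and C7 is set by protonation.
3. 18 ⇒ enone 8 by conjugate alkynylation with Mannich trapping (C6), dehydrogenation and Morita–Baylis–Hillman hydroxymethylation.
4. 8 ⇒ silyl enol ether 5 by dibromocarbene one-carbon ring expansion. Only one carbocycle is involved: the six-membered ring of 1 is enlarged to the seven-membered ring in step 2.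
5. 5 ⇒ 3-methylcyclohex-2-enone 1 + homoprenyl bromide 2 (copper-catalysed asymmetric conjugate addition sets C5).

Assumption and numbering: ring atoms are called C1 (ring C=O), C2 (CH2OH-bearing), C3, C4, C5 (quaternary), C6 (enol-ester-bearing), C7 (2-oxopropyl-bearing); the target is read as 5R,6S,7R with a Z enol ester, i.e. homoprenyl, C6 and C7 substituents all cis.

**Step 1**
Reactants: 1 3-methylcyclohex-2-en-1-one; 2 5-bromo-2-methylpent-2-ene
Product: 5 (S)-trimethyl{[3-methyl-3-(4-methylpent-3-en-1-yl)cyclohex-1-en-1-yl]oxy}silane, via Grignard reagent 3 (not isolated), via magnesium enolate 4 (not isolated)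
Conditions: 2, Mg, Et2O; then 1, Cu(OTf)2 (3 mol %), chiral C2-symmetric imidazolinium salt (carbene precursor, 4 mol %), Et2O, 0 °C; then Me3SiCl, Et3N, 0 °C → rt
Reagents that add atoms: chlorotrimethylsilane C[Si](C)(C)Cl
Why: Copper-catalysed asymmetric conjugate addition of a Grignard reagent to a β-methyl enone sets the quaternary carbon (future C5) as S under catalyst control (ligand enantiomer chosen accordingly), and silylation of the magnesium enolate fixes the enol double bond toward the quaternary carbon.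

**Step 2**
Reactants: 5 (S)-silyl enol ether
Product: 7 (S)-2-bromo-4-methyl-4-(4-methylpent-3-en-1-yl)cyclohept-2-en-1-one, via dibromocyclopropane 6 (not isolated)
Conditions: CHBr3 (1.05 equiv), KOtBu, pentane, −25 °C → rt
Reagents that add atoms: bromoform BrC(Br)Br
Why: Dibromocarbene cyclopropanation of the electron-rich silyl enol ether (expected to react ahead of the trisubstituted side-chain alkene) is followed by cyclopropyl-to-allyl electrocyclic ring opening with loss of Me3SiBr, a one-carbon ring expansion that touches no stereocentre.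

**Step 3**
Reactants: 7 (S)-2-bromo enone
Product: 8 (S)-4-methyl-4-(4-methylpent-3-en-1-yl)cyclohept-2-en-1-one
Conditions: Pd(OAc)2 (5 mol %), PPh3, HCO2H, Et3N, DMF, 60 °C
Reagents that add atoms: none
Why: Palladium-catalysed formate hydrogenolysis of the vinyl bromide (oxidative addition to zerovalent palladium, formate decarboxylation, C–H reductive elimination) removes bromine while leaving the enone and side-chain alkene intact.

**Step 4**
Reactants: 8 (S)-enone; 9 ethynyltrimethylsilane
Product: 12 (3S,4S)-2-[(dimethylamino)methyl]-4-methyl-4-(4-methylpent-3-en-1-yl)-3-[(trimethylsilyl)ethynyl]cycloheptan-1-one as a mixture of C2 epimers, via alkynylalane 10 (not isolated), via aluminium enolate 11 (not isolated)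
Conditions: 9, n-BuLi, then Me2AlCl, t-BuOMe, 0 °C; then 8, Ni(acac)2 (5 mol %), chiral cyano-bis(oxazoline) ligand (6 mol %), 0 °C; then CH2=NMe2+ I−, THF, −40 → 0 °C
Reagents that add atoms: N,N-dimethylmethyleneiminium iodide (Eschenmoser's salt) C=[N+](C)C.[I-]
Why: Proposed new method: nickel-catalysed enantioselective conjugate addition of a dimethylaluminium acetylide (closest known case: cyclohexenone) is extended to this γ,γ-disubstituted cycloheptenone, where the adjacent quaternary carbon (methyl versus CH2R) gives almost no substrate bias, so the chiral nickel–bis(oxazoline) catalyst (ligand enantiomer chosen to deliver the alkynyl group syn to the homoprenyl group) sets C6 as S, and the aluminium enolate is trapped in a Mannich reaction that masks the later exocyclic methylene (configuration at that carbon is irrelevant).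

**Step 5**
Reactants: 12 Mannich base
Product: 14 (5R,6S)-7-[(dimethylamino)methyl]-5-methyl-5-(4-methylpent-3-en-1-yl)-6-[(trimethylsilyl)ethynyl]cyclohept-2-en-1-one, via lithium enolate 13 (not isolated)
Conditions: LiN(iPr)2, THF, −78 °C; then PhS(Cl)=N-tBu, −78 °C
Reagents that add atoms: none
Why: Kinetic deprotonation takes place at the unhindered C2 methylene (C7 is tertiary and flanked by two branched carbons) and the Mukaiyama dehydrogenation (sulfinimidoyl chloride, syn elimination) gives the C2=C3 enone without touching C5 or C6.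

**Step 6**
Reactants: 14 amino enone
Product: 15 (5R,6S)-7-[(dimethylamino)methyl]-2-(hydroxymethyl)-5-methyl-5-(4-methylpent-3-en-1-yl)-6-[(trimethylsilyl)ethynyl]cyclohept-2-en-1-one
Conditions: aq. HCHO (37 %), DMAP (0.3 equiv), THF/H2O, rt
Reagents that add atoms: formaldehyde C=O
Why: Morita–Baylis–Hillman reaction: DMAP adds to the enone β-carbon C3, the enolate attacks formaldehyde at C2 and loss of DMAP gives the 2-(hydroxymethyl) enone with no new stereocentre.

**Step 7**
Reactants: 15 hydroxymethyl enone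
Product: 18 (5R,6S)-6-ethynyl-2-(hydroxymethyl)-5-methyl-5-(4-methylpent-3-en-1-yl)-7-methylidenecyclohept-2-en-1-one, via terminal alkyne 16 (not isolated), via ammonium iodide 17 (not isolated)
Conditions: Bu4NF, THF, 0 °C; then MeI, rt; then aq. NaHCO3, CH2Cl2, rt
Reagents that add atoms: none
Why: Fluoride protodesilylation frees the terminal alkyne, N-methylation turns the Mannich base into a trimethylammonium leaving group and NaHCO3 triggers a Hofmann-type E1cB elimination to the exocyclic methylene ketone, conditions too mild to epimerise C6.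

**Step 8**
Reactants: 18 exocyclic methylene dienone; 19 pyruvic acid (2-oxopropanoic acid)
Product: 20 (5R,6S,7R)-6-ethynyl-2-(hydroxymethyl)-5-methyl-5-(4-methylpent-3-en-1-yl)-7-(2-oxopropyl)cyclohept-2-en-1-one
Conditions: 19 (2 equiv), 1,2,3,5-tetrakis(carbazol-9-yl)-4,6-dicyanobenzene (4CzIPN, 2 mol %), K2HPO4, DMF/H2O, blue LEDs, 20 °C
Reagents that add atoms: none
Why: Photoredox decarboxylative radical conjugate acylation (a radical Stetter-type hydroacylation): the nucleophilic acetyl radical from pyruvate, a polarity-reversed acetyl unit, adds to the terminal carbon of the exocyclic enone, the α-keto radical is reduced to the ring enolate, and kinetic protonation at C7 opposite the C6 ethynyl group gives the cis (7R) 1,4-diketone under near-neutral conditions that do not equilibrate C7.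

**Step 9**
Reactants: 20 alkynyl diketone; 21 3-methylbut-2-enoic acid
Product: 22 (Z)-2-[(1S,2R,7R)-5-(hydroxymethyl)-2-methyl-2-(4-methylpent-3-en-1-yl)-6-oxo-7-(2-oxopropyl)cyclohept-4-en-1-yl]ethenyl 3-methylbut-2-enoate (target)
Conditions: 21 (1.2 equiv), Ru(η3-CH2C(CH3)CH2)2(Ph2P(CH2)4PPh2) (2 mol %), toluene, 60 °C
Reagents that add atoms: none
Why: Ruthenium-catalysed anti-Markovnikov addition of a carboxylic acid to a terminal alkyne (via a ruthenium vinylidene) gives the Z enol ester selectively, and the base-free, weakly acidic medium leaves C7, the ketones and the free alcohol untouched.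

**Compound list**
1 | 3-methylcyclohex-2-en-1-one | CC1=CC(=O)CCC1 | starting material
2 | 5-bromo-2-methylpent-2-ene | CC(C)=CCCBr | starting material
3 | (4-methylpent-3-en-1-yl)magnesium bromide | CC(C)=CCC[Mg]Br | intermediate
4 | bromomagnesium (S)-3-methyl-3-(4-methylpent-3-en-1-yl)cyclohex-1-en-1-olate | Br[Mg]OC1=C[C@](C)(CCC=C(C)C)CCC1 | intermediate
5 | (S)-trimethyl{[3-methyl-3-(4-methylpent-3-en-1-yl)cyclohex-1-en-1-yl]oxy}silane | C[Si](C)(C)OC1=C[C@](C)(CCC=C(C)C)CCC1 | intermediate
6 | (5S)-7,7-dibromo-5-methyl-5-(4-methylpent-3-en-1-yl)-1-(trimethylsilyloxy)bicyclo[4.1.0]heptane (both cyclopropane faces) | C[Si](C)(C)OC12CCC[C@@](C)(CCC=C(C)C)C1C2(Br)Br | intermediate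
7 | (S)-2-bromo-4-methyl-4-(4-methylpent-3-en-1-yl)cyclohept-2-en-1-one | O=C1CCC[C@@](C)(CCC=C(C)C)C=C1Br | intermediate
8 | (S)-4-methyl-4-(4-methylpent-3-en-1-yl)cyclohept-2-en-1-one | O=C1CCC[C@@](C)(CCC=C(C)C)C=C1 | intermediate
9 | ethynyltrimethylsilane | C#C[Si](C)(C)C | starting material
10 | dimethyl[(trimethylsilyl)ethynyl]aluminium | C[Al](C)C#C[Si](C)(C)C | intermediate
11 | dimethylaluminium (3S,4S)-4-methyl-4-(4-methylpent-3-en-1-yl)-3-[(trimethylsilyl)ethynyl]cyclohept-1-en-1-olate | C[Al](C)OC1=C[C@H](C#C[Si](C)(C)C)[C@](C)(CCC=C(C)C)CCC1 | intermediate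
12 | (3S,4S)-2-[(dimethylamino)methyl]-4-methyl-4-(4-methylpent-3-en-1-yl)-3-[(trimethylsilyl)ethynyl]cycloheptan-1-one (C2 epimers) | CN(C)CC1C(=O)CCC[C@@](C)(CCC=C(C)C)[C@H]1C#C[Si](C)(C)C | intermediate
13 | lithium enolate of 12 (enolate double bond between the carbonyl carbon and the unsubstituted α-methylene) | CN(C)CC1C(O[Li])=CCC[C@@](C)(CCC=C(C)C)[C@H]1C#C[Si](C)(C)C | intermediate
14 | (5R,6S)-7-[(dimethylamino)methyl]-5-methyl-5-(4-methylpent-3-en-1-yl)-6-[(trimethylsilyl)ethynyl]cyclohept-2-en-1-one | CN(C)CC1C(=O)C=CC[C@@](C)(CCC=C(C)C)[C@H]1C#C[Si](C)(C)C | intermediate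
15 | (5R,6S)-7-[(dimethylamino)methyl]-2-(hydroxymethyl)-5-methyl-5-(4-methylpent-3-en-1-yl)-6-[(trimethylsilyl)ethynyl]cyclohept-2-en-1-one | CN(C)CC1C(=O)C(CO)=CC[C@@](C)(CCC=C(C)C)[C@H]1C#C[Si](C)(C)C | intermediate
16 | (5R,6S)-7-[(dimethylamino)methyl]-6-ethynyl-2-(hydroxymethyl)-5-methyl-5-(4-methylpent-3-en-1-yl)cyclohept-2-en-1-one | CN(C)CC1C(=O)C(CO)=CC[C@@](C)(CCC=C(C)C)[C@H]1C#C | intermediate
17 | N-methylated 16: the corresponding (cycloheptenonyl)methyl-trimethylammonium iodide | C[N+](C)(C)CC1C(=O)C(CO)=CC[C@@](C)(CCC=C(C)C)[C@H]1C#C.[I-] | intermediate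
18 | (5R,6S)-6-ethynyl-2-(hydroxymethyl)-5-methyl-5-(4-methylpent-3-en-1-yl)-7-methylidenecyclohept-2-en-1-one | C=C1C(=O)C(CO)=CC[C@@](C)(CCC=C(C)C)[C@H]1C#C | intermediate
19 | pyruvic acid (2-oxopropanoic acid) | CC(=O)C(=O)O | starting material
20 | (5R,6S,7R)-6-ethynyl-2-(hydroxymethyl)-5-methyl-5-(4-methylpent-3-en-1-yl)-7-(2-oxopropyl)cyclohept-2-en-1-one | CC(=O)C[C@H]1C(=O)C(CO)=CC[C@@](C)(CCC=C(C)C)[C@H]1C#C | intermediate
21 | 3-methylbut-2-enoic acid | CC(C)=CC(=O)O | starting material
22 | (Z)-2-[(1S,2R,7R)-5-(hydroxymethyl)-2-methyl-2-(4-methylpent-3-en-1-yl)-6-oxo-7-(2-oxopropyl)cyclohept-4-en-1-yl]ethenyl 3-methylbut-2-enoate | CC(=O)C[C@H]1C(=O)C(CO)=CC[C@@](C)(CCC=C(C)C)[C@H]1/C=C\OC(=O)C=C(C)C | target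

**Totals**
Total step count: 9. Longest linear sequence: 9 steps (from 1; all other inputs are commercial).

**Three steps most likely to fail**

Step 2. Dibromocarbene may also cyclopropanate the trisubstituted side-chain alkene. The fallback sets out from 1 and comes back at 8, carrying the side chain as an acetal so that no second alkene is present. The same copper-catalysed conjugate addition, run with the Grignard reagent of commercial 2-(2-bromoethyl)-1,3-dioxolane and trapped with Me3SiCl, gives (S)-{[3-[2-(1,3-dioxolan-2-yl)ethyl]-3-methylcyclohex-1-en-1-yl]oxy}trimethylsilane F1. CHBr3/KOtBu ring expansion gives (S)-2-bromo-4-[2-(1,3-dioxolan-2-yl)ethyl]-4-methylcyclohept-2-en-1-one F2. Pd(OAc)2/HCO2H/Et3N gives (S)-4-[2-(1,3-dioxolan-2-yl)ethyl]-4-methylcyclohept-2-en-1-one F3. Aqueous acid gives 3-[(S)-1-methyl-4-oxocyclohept-2-en-1-yl]propanal F4. Wittig olefination with Ph3P=C(CH3)2 at −78 °C (the aldehyde reacts before the enone) installs the trisubstituted alkene and returns 8.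

Step 4. The nickel catalyst may be too slow at the hindered β-carbon or may not control the face. The fallback sets out from 8 and comes back at 12, setting C6 by hydride delivery instead of C–C bond formation. The zinc acetylide of 9 is added with Me3SiOTf activation, without stereocontrol, to give trimethyl{[(4S)-4-methyl-4-(4-methylpent-3-en-1-yl)-3-[(trimethylsilyl)ethynyl]cyclohept-1-en-1-yl]oxy}silane (C3 epimers) F5. Saegusa–Ito oxidation with Pd(OAc)2 gives (S)-4-methyl-4-(4-methylpent-3-en-1-yl)-3-[(trimethylsilyl)ethynyl]cyclohept-2-en-1-one F6. Catalyst-controlled copper hydride 1,4-reduction (Cu(OAc)2, chiral bisphosphine, silane) then delivers hydrogen to C6 from the methyl face, and the resulting enol silane is trapped with CH2=NMe2+ I− to return 12.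

Step 8. Face selectivity of the C7 protonation may be low because the ethynyl group is small, and the radical may add elsewhere. The fallback sets out from 18 and comes back at 20 by a closed-shell route. Michael addition of nitroethane (nitronate as acyl-anion equivalent, catalytic tetramethylguanidine, 0 °C) to the exocyclic enone gives (5R,6S,7R)-6-ethynyl-2-(hydroxymethyl)-5-methyl-5-(4-methylpent-3-en-1-yl)-7-(2-nitropropyl)cyclohept-2-en-1-one (nitro-carbon epimers) F7. A buffered TiCl3 Nef reaction converts the nitro group to the methyl ketone and returns 20; a wrong C7 epimer can be re-equilibrated and recycled.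

**Further compounds**
F1 | step 2 | (S)-{[3-[2-(1,3-dioxolan-2-yl)ethyl]-3-methylcyclohex-1-en-1-yl]oxy}trimethylsilane | C[Si](C)(C)OC1=C[C@](C)(CCC2OCCO2)CCC1
F2 | step 2 | (S)-2-bromo-4-[2-(1,3-dioxolan-2-yl)ethyl]-4-methylcyclohept-2-en-1-one | O=C1CCC[C@@](C)(CCC2OCCO2)C=C1Br
F3 | step 2 | (S)-4-[2-(1,3-dioxolan-2-yl)ethyl]-4-methylcyclohept-2-en-1-one | O=C1CCC[C@@](C)(CCC2OCCO2)C=C1
F4 | step 2 | 3-[(S)-1-methyl-4-oxocyclohept-2-en-1-yl]propanal | O=C1CCC[C@@](C)(CCC=O)C=C1
F5 | step 4 | trimethyl{[(4S)-4-methyl-4-(4-methylpent-3-en-1-yl)-3-[(trimethylsilyl)ethynyl]cyclohept-1-en-1-yl]oxy}silane (C3 epimers) | C[Si](C)(C)OC1=CC(C#C[Si](C)(C)C)[C@](C)(CCC=C(C)C)CCC1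
F6 | step 4 | (S)-4-methyl-4-(4-methylpent-3-en-1-yl)-3-[(trimethylsilyl)ethynyl]cyclohept-2-en-1-one | O=C1CCC[C@@](C)(CCC=C(C)C)C(C#C[Si](C)(C)C)=C1
F7 | step 8 | (5R,6S,7R)-6-ethynyl-2-(hydroxymethyl)-5-methyl-5-(4-methylpent-3-en-1-yl)-7-(2-nitropropyl)cyclohept-2-en-1-one (nitro-carbon epimers) | CC([N+](=O)[O-])C[C@H]1C(=O)C(CO)=CC[C@@](C)(CCC=C(C)C)[C@H]1C#C
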